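**Retrosynthetic overview**

1. Target ⇐ O‑desilylation ⇐ SN2 opening at C8 of a 7,8‑epoxide by 3‑methylbutanoic acid (sets the trans C7‑OH/C8‑ester pair). The epoxide and the cis‑fused γ‑lactone (last ring) come from iodolactonisation of a cycloheptenyl acrylate, then closure by the C7 hydroxyl.
2. Tertiary α′‑hydroxy (Z)‑enone ⇐ 1,2‑addition of lithiated 1‑methoxybuta‑1,2‑diene (masked (Z)‑crotonoyl anion) to a 4‑substituted cyclohept‑2‑enone.
3. Cycloheptenone ⇐ one‑carbon ring expansion of a cyclohexanone‑derived siloxycyclopropane with FeCl3 (β‑scission of a cyclopropoxy radical). This is the key step; the CH2 from CH2I2 becomes C8.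
4. Silyl enol ether ⇐ new Ni‑catalysed reductive conjugate alkenylation of a (5R,6S)‑5‑silyloxy‑6‑methylcyclohex‑2‑enone with methyl 2‑bromoacrylate.
5. That enone ⇐ 2‑methylcyclohex‑2‑enone by asymmetric conjugate borylation/oxidation, silylation and Saegusa oxidation. Ring order: cyclohexane (bought) → cycloheptane → γ‑lactone.

Assumption: locants C3a–C8a in the Why lines are those of the target's cyclohepta[b]furan‑2‑one core; TBS = tert‑butyldimethylsilyl, TES = triethylsilyl, TMS = trimethylsilyl, NIS = N‑iodosuccinimide.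

**Route**

Step 1
Reactants: 1 2‑methylcyclohex‑2‑en‑1‑one
Product: 3 (2S,3R)‑3‑hydroxy‑2‑methylcyclohexan‑1‑one, via boryl ketone 2 (not isolated)
Conditions: B2pin2, CuCl (5 mol%), QuinoxP* (6 mol%, the antipode that gives 3R), NaOt‑Bu (10 mol%), MeOH, THF, rt; then NaBO3·4H2O, THF/H2O, rt
Reagents that add atoms: bis(pinacolato)diboron CC1(C)OB(OC1(C)C)B1OC(C)(C)C(C)(C)O1 (boron of 2 only); sodium perborate [Na+].[O-]OB=O (hydroxyl oxygen of 3)
Why: Copper‑catalysed enantioselective conjugate borylation under a chiral bisphosphine sets the future C5 carbinol centre as 3R, the basic medium equilibrates the α‑methyl centre (future C6) to the trans 2S isomer, and perborate oxidation replaces boron by hydroxyl with retention.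

Step 2
Reactants: 3 (2S,3R)‑3‑hydroxy‑2‑methylcyclohexan‑1‑one
Product: 4 (2S,3R)‑3‑[(tert‑butyldimethylsilyl)oxy]‑2‑methylcyclohexan‑1‑one
Conditions: TBSCl, imidazole, DMF, rt
Reagents that add atoms: tert‑butyl(chloro)dimethylsilane CC(C)(C)[Si](C)(C)Cl
Why: Imidazole‑promoted silylation of the secondary alcohol gives a TBS ether that masks the future C5 hydroxyl until the last step.

Step 3
Reactants: 4 (2S,3R)‑3‑[(tert‑butyldimethylsilyl)oxy]‑2‑methylcyclohexan‑1‑one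
Product: 6 (5R,6S)‑5‑[(tert‑butyldimethylsilyl)oxy]‑6‑methylcyclohex‑2‑en‑1‑one, via TMS enol ether 5 (not isolated)
Conditions: LiN(i‑Pr)2, TMSCl, THF, −78 °C; then Pd(OAc)2 (1.05 equiv), MeCN, rt
Reagents that add atoms: chlorotrimethylsilane C[Si](C)(C)Cl (silyl group of 5 only)
Why: Kinetic deprotonation at the unsubstituted α‑methylene with silyl trapping, then Saegusa–Ito oxidation (palladium enolate, β‑hydride elimination), places the enone on the side away from the methyl group under neutral conditions that leave both stereocentres untouched.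

Step 4
Reactants: 6 (5R,6S)‑5‑[(tert‑butyldimethylsilyl)oxy]‑6‑methylcyclohex‑2‑en‑1‑one; 7 methyl 2‑bromoprop‑2‑enoate
Product: 8 methyl 2‑[(1R,4S,5R)‑5‑[(tert‑butyldimethylsilyl)oxy]‑4‑methyl‑3‑[(triethylsilyl)oxy]cyclohex‑2‑en‑1‑yl]prop‑2‑enoate
Conditions: NiCl2(dme) (10 mol%), neocuproine (10 mol%), Mn powder (2 equiv), Et3SiCl (1.5 equiv), DMF, rt, 7 added over 4 h
Reagents that add atoms: chlorotriethylsilane CC[Si](CC)(CC)Cl
Why: Proposed new method: zerovalent nickel and Et3SiCl add to the enone to give an η3‑1‑silyloxyallyl nickel species on the face anti to the silyloxy group, Mn‑driven oxidative addition of the C–Br bond of the 2‑bromoacrylate and C–C reductive elimination then place the 1‑(methoxycarbonyl)vinyl group trans to OTBS (future C3a) and release the silyl enol ether regiospecifically; the closest known reaction type is the nickel‑catalysed reductive conjugate addition of aryl and simple alkenyl halides to enones with chlorosilane trapping, which has not been shown for 2‑haloacrylates.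

Step 5
Reactants: 8 methyl 2‑[(1R,4S,5R)‑5‑[(tert‑butyldimethylsilyl)oxy]‑4‑methyl‑3‑[(triethylsilyl)oxy]cyclohex‑2‑en‑1‑yl]prop‑2‑enoate; 9 diiodomethane
Product: 10 methyl 2‑[(1S,2R,4R,5S,6R)‑4‑[(tert‑butyldimethylsilyl)oxy]‑5‑methyl‑6‑[(triethylsilyl)oxy]bicyclo[4.1.0]heptan‑2‑yl]prop‑2‑enoate
Conditions: Et2Zn (2 equiv), CH2Cl2, 0 °C to rt
Reagents that add atoms: none
Why: Simmons–Smith cyclopropanation (Furukawa variant) is selective for the electron‑rich silyl enol ether over the electron‑poor acrylate, and the two new cyclopropane stereocentres (drawn anti to the side chain) are erased in the next step.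

Step 6
Reactants: 10 methyl 2‑[(1S,2R,4R,5S,6R)‑4‑[(tert‑butyldimethylsilyl)oxy]‑5‑methyl‑6‑[(triethylsilyl)oxy]bicyclo[4.1.0]heptan‑2‑yl]prop‑2‑enoate
Product: 12 methyl 2‑[(1R,5S,6R)‑6‑[(tert‑butyldimethylsilyl)oxy]‑5‑methyl‑4‑oxocyclohept‑2‑en‑1‑yl]prop‑2‑enoate, via β‑chloro ketone 11 (not isolated)
Conditions: FeCl3 (2.2 equiv), DMF, 0 °C to rt; then NaOAc, MeOH, 40 °C
Reagents that add atoms: iron trichloride Cl[Fe](Cl)Cl (chlorine of 11 only)
Why: Ito–Saegusa ring expansion, in which single‑electron oxidation of the siloxycyclopropane by FeCl3 gives a cyclopropoxy radical whose β‑scission cleaves the internal bond to the secondary radical, chlorine transfer gives the ring‑enlarged β‑chloro ketone, and acetate‑induced loss of HCl gives the cyclohept‑2‑enone with the C3a, C5 and C6 centres untouched.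

Step 7
Reactants: 13 but‑2‑yn‑1‑ol
Product: 15 1‑methoxybuta‑1,2‑diene, via 1‑methoxybut‑2‑yne 14 (not isolated)
Conditions: KOH, MeI, DMSO, 20 °C; then KOt‑Bu (0.2 equiv), 50 °C, distil
Reagents that add atoms: iodomethane CI
Why: Williamson methylation followed by base‑catalysed propargyl‑to‑allenyl ether isomerisation gives the volatile allenyl ether that serves as a masked (Z)‑crotonoyl unit.

Step 8
Reactants: 12 methyl 2‑[(1R,5S,6R)‑6‑[(tert‑butyldimethylsilyl)oxy]‑5‑methyl‑4‑oxocyclohept‑2‑en‑1‑yl]prop‑2‑enoate; 15 1‑methoxybuta‑1,2‑diene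
Product: 18 methyl 2‑[(1R,4R,5S,6R)‑4‑[(2Z)‑but‑2‑enoyl]‑6‑[(tert‑butyldimethylsilyl)oxy]‑4‑hydroxy‑5‑methylcyclohept‑2‑en‑1‑yl]prop‑2‑enoate, via lithiated allenyl ether 16 (not isolated), via allenyl ether carbinol 17 (not isolated)
Conditions: 15, n‑BuLi, THF, −78 °C; add 12, −78 °C; then 5% aq H2SO4, THF, 0 °C
Reagents that add atoms: n‑butyllithium [Li]CCCC (lithium of 16 only); water O (ketone oxygen of 18)
Why: α‑Lithiation of the allenyl ether gives a hard acyl‑anion equivalent that adds 1,2 to the enone from the face anti to the adjacent C6 methyl (setting C7 with its oxygen cis to that methyl), and kinetic protonation of the allenyl ether at its central carbon anti to the terminal methyl during cold acid hydrolysis gives the (Z)‑enone.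

Step 9
Reactants: 18 methyl 2‑[(1R,4R,5S,6R)‑4‑[(2Z)‑but‑2‑enoyl]‑6‑[(tert‑butyldimethylsilyl)oxy]‑4‑hydroxy‑5‑methylcyclohept‑2‑en‑1‑yl]prop‑2‑enoate
Product: 20 (3aS,5R,6S,7S,8R,8aR)‑7‑[(2Z)‑but‑2‑enoyl]‑5‑[(tert‑butyldimethylsilyl)oxy]‑7,8‑epoxy‑6‑methyl‑3‑methylideneoctahydro‑2H‑cyclohepta[b]furan‑2‑one, via iodolactone 19 (not isolated)
Conditions: NIS (1.1 equiv), MeCN/H2O (20:1), 0 °C, dark; then K2CO3, 0 °C to rt
Reagents that add atoms: N‑iodosuccinimide O=C1CCC(=O)N1I (iodine of 19 only); water O (lactone carbonyl oxygen)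
Why: Iodolactonisation, in which the ester carbonyl can only close the cis‑fused γ‑lactone at C8a from the face of the C3a side chain so that iodine is delivered to C8 on the opposite face, anti to the C7 hydroxyl, which then displaces it by intramolecular SN2 under mild base to give the 7,8‑epoxide on the hydroxyl face.

Step 10
Reactants: 20 (3aS,5R,6S,7S,8R,8aR)‑7‑[(2Z)‑but‑2‑enoyl]‑5‑[(tert‑butyldimethylsilyl)oxy]‑7,8‑epoxy‑6‑methyl‑3‑methylideneoctahydro‑2H‑cyclohepta[b]furan‑2‑one; 21 3‑methylbutanoic acid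
Product: 22 (3aS,5R,6S,7S,8S,8aR)‑7‑[(2Z)‑but‑2‑enoyl]‑5‑[(tert‑butyldimethylsilyl)oxy]‑7‑hydroxy‑6‑methyl‑3‑methylidene‑2‑oxooctahydro‑2H‑cyclohepta[b]furan‑8‑yl 3‑methylbutanoate
Conditions: 21 (10 equiv), Cs2CO3 (0.3 equiv), toluene, 60 °C
Reagents that add atoms: none
Why: Carboxylate ring opening of the epoxide by SN2 attack at the only accessible carbon (secondary C8, since C7 is quaternary and α to the ketone) proceeds with inversion and places the 3‑methylbutanoate trans to the regenerated C7 hydroxyl.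

Step 11
Reactants: 22 (3aS,5R,6S,7S,8S,8aR)‑7‑[(2Z)‑but‑2‑enoyl]‑5‑[(tert‑butyldimethylsilyl)oxy]‑7‑hydroxy‑6‑methyl‑3‑methylidene‑2‑oxooctahydro‑2H‑cyclohepta[b]furan‑8‑yl 3‑methylbutanoate
Product: 23 (3aS,5R,6S,7S,8S,8aR)‑7‑[(2Z)‑but‑2‑enoyl]‑5,7‑dihydroxy‑6‑methyl‑3‑methylidene‑2‑oxooctahydro‑2H‑cyclohepta[b]furan‑8‑yl 3‑methylbutanoate
Conditions: 48% aq HF, MeCN, 0 °C to rt
Reagents that add atoms: none
Why: Acidic fluoride cleavage of the secondary TBS ether (silyl ether deprotection) is compatible with the ester, the lactone and the (Z)‑enone and leaves all stereocentres untouched.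

**Compound list**

1 | 2‑methylcyclohex‑2‑en‑1‑one | CC1=CCCCC1=O | starting material
2 | (2S,3R)‑2‑methyl‑3‑(4,4,5,5‑tetramethyl‑1,3,2‑dioxaborolan‑2‑yl)cyclohexan‑1‑one | O=C1CCC[C@@H](B2OC(C)(C)C(C)(C)O2)[C@@H]1C | intermediate (not isolated)
3 | (2S,3R)‑3‑hydroxy‑2‑methylcyclohexan‑1‑one (trans) | O=C1CCC[C@@H](O)[C@@H]1C | intermediate
4 | (2S,3R)‑3‑[(tert‑butyldimethylsilyl)oxy]‑2‑methylcyclohexan‑1‑one | O=C1CCC[C@@H](O[Si](C)(C)C(C)(C)C)[C@@H]1C | intermediate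
5 | tert‑butyldimethyl{[(1R,2S)‑2‑methyl‑3‑[(trimethylsilyl)oxy]cyclohex‑3‑en‑1‑yl]oxy}silane | C[Si](C)(C)OC1=CCC[C@@H](O[Si](C)(C)C(C)(C)C)[C@@H]1C | intermediate (not isolated)
6 | (5R,6S)‑5‑[(tert‑butyldimethylsilyl)oxy]‑6‑methylcyclohex‑2‑en‑1‑one | O=C1C=CC[C@@H](O[Si](C)(C)C(C)(C)C)[C@@H]1C | intermediate
7 | methyl 2‑bromoprop‑2‑enoate | C=C(Br)C(=O)OC | starting material
8 | methyl 2‑[(1R,4S,5R)‑5‑[(tert‑butyldimethylsilyl)oxy]‑4‑methyl‑3‑[(triethylsilyl)oxy]cyclohex‑2‑en‑1‑yl]prop‑2‑enoate | CC[Si](CC)(CC)OC1=C[C@H](C(=C)C(=O)OC)C[C@@H](O[Si](C)(C)C(C)(C)C)[C@@H]1C | intermediate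
9 | diiodomethane | ICI | starting material
10 | methyl 2‑[(1S,2R,4R,5S,6R)‑4‑[(tert‑butyldimethylsilyl)oxy]‑5‑methyl‑6‑[(triethylsilyl)oxy]bicyclo[4.1.0]heptan‑2‑yl]prop‑2‑enoate | CC[Si](CC)(CC)O[C@]12C[C@H]1[C@H](C(=C)C(=O)OC)C[C@@H](O[Si](C)(C)C(C)(C)C)[C@@H]2C | intermediate
11 | methyl 2‑[(1S,5S,6R)‑6‑[(tert‑butyldimethylsilyl)oxy]‑2‑chloro‑5‑methyl‑4‑oxocycloheptyl]prop‑2‑enoate (both C2 epimers) | O=C1CC(Cl)[C@H](C(=C)C(=O)OC)C[C@@H](O[Si](C)(C)C(C)(C)C)[C@@H]1C | intermediate (not isolated)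
12 | methyl 2‑[(1R,5S,6R)‑6‑[(tert‑butyldimethylsilyl)oxy]‑5‑methyl‑4‑oxocyclohept‑2‑en‑1‑yl]prop‑2‑enoate | O=C1C=C[C@H](C(=C)C(=O)OC)C[C@@H](O[Si](C)(C)C(C)(C)C)[C@@H]1C | intermediate
13 | but‑2‑yn‑1‑ol | CC#CCO | starting material
14 | 1‑methoxybut‑2‑yne | CC#CCOC | intermediate (not isolated)
15 | 1‑methoxybuta‑1,2‑diene (racemic) | CC=C=COC | intermediate
16 | (1‑methoxybuta‑1,2‑dien‑1‑yl)lithium | [Li]C(OC)=C=CC | intermediate (not isolated)
17 | methyl 2‑[(1R,4R,5S,6R)‑6‑[(tert‑butyldimethylsilyl)oxy]‑4‑hydroxy‑4‑(1‑methoxybuta‑1,2‑dien‑1‑yl)‑5‑methylcyclohept‑2‑en‑1‑yl]prop‑2‑enoate (allene axis unassigned) | CC=C=C(OC)[C@@]1(O)C=C[C@H](C(=C)C(=O)OC)C[C@@H](O[Si](C)(C)C(C)(C)C)[C@@H]1C | intermediate (not isolated)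
18 | methyl 2‑[(1R,4R,5S,6R)‑4‑[(2Z)‑but‑2‑enoyl]‑6‑[(tert‑butyldimethylsilyl)oxy]‑4‑hydroxy‑5‑methylcyclohept‑2‑en‑1‑yl]prop‑2‑enoate | C/C=C\C(=O)[C@@]1(O)C=C[C@H](C(=C)C(=O)OC)C[C@@H](O[Si](C)(C)C(C)(C)C)[C@@H]1C | intermediate
19 | (3aS,5R,6S,7R,8S,8aR)‑7‑[(2Z)‑but‑2‑enoyl]‑5‑[(tert‑butyldimethylsilyl)oxy]‑7‑hydroxy‑8‑iodo‑6‑methyl‑3‑methylideneoctahydro‑2H‑cyclohepta[b]furan‑2‑one | C=C1C(=O)O[C@@H]2[C@H]1C[C@@H](O[Si](C)(C)C(C)(C)C)[C@H](C)[C@@](O)(C(=O)/C=C\C)[C@H]2I | intermediate (not isolated)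
20 | (3aS,5R,6S,7S,8R,8aR)‑7‑[(2Z)‑but‑2‑enoyl]‑5‑[(tert‑butyldimethylsilyl)oxy]‑7,8‑epoxy‑6‑methyl‑3‑methylideneoctahydro‑2H‑cyclohepta[b]furan‑2‑one | C=C1C(=O)O[C@@H]2[C@H]1C[C@@H](O[Si](C)(C)C(C)(C)C)[C@H](C)[C@]3(C(=O)/C=C\C)O[C@H]23 | intermediate
21 | 3‑methylbutanoic acid | CC(C)CC(=O)O | starting material
22 | (3aS,5R,6S,7S,8S,8aR)‑7‑[(2Z)‑but‑2‑enoyl]‑5‑[(tert‑butyldimethylsilyl)oxy]‑7‑hydroxy‑6‑methyl‑3‑methylidene‑2‑oxooctahydro‑2H‑cyclohepta[b]furan‑8‑yl 3‑methylbutanoate | C=C1C(=O)O[C@@H]2[C@H]1C[C@@H](O[Si](C)(C)C(C)(C)C)[C@H](C)[C@@](O)(C(=O)/C=C\C)[C@H]2OC(=O)CC(C)C | intermediate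
23 | (3aS,5R,6S,7S,8S,8aR)‑7‑[(2Z)‑but‑2‑enoyl]‑5,7‑dihydroxy‑6‑methyl‑3‑methylidene‑2‑oxooctahydro‑2H‑cyclohepta[b]furan‑8‑yl 3‑methylbutanoate | C=C1C(=O)O[C@@H]2[C@H]1C[C@@H](O)[C@H](C)[C@@](O)(C(=O)/C=C\C)[C@H]2OC(=O)CC(C)C | target

**Step count and risks**

Total step count: 11. Longest linear sequence: 10 (steps 1–6 and 8–11; step 7 makes the allenyl ether).

Steps most likely to fail:

- **Step 4 (proposed new step).** The bromoacrylate may homocouple, be reduced or polymerise faster than it couples with the allylnickel species. The fallback uses known chemistry, sets out from 6 and comes back at 12. Copper‑catalysed conjugate addition of isopropenylmagnesium bromide to 6 with Et3SiCl trapping (CuBr·SMe2 cat., THF, −78 °C) gives isopropenyl triethylsilyl enol ether F1. Simmons–Smith cyclopropanation (Et2Zn, CH2I2) gives siloxycyclopropane F2. FeCl3 in DMF gives ring‑enlarged chloro ketone F3, which is not isolated and loses HCl with NaOAc to give isopropenyl cycloheptenone F4. Allylic oxidation of the isopropenyl methyl group (SeO2 cat., t‑BuOOH, CH2Cl2) gives enal F5. Oxidation with NaClO2/NaH2PO4/2‑methylbut‑2‑ene gives acrylic acid F6, and TMSCHN2 in MeOH/toluene gives 12.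

- **Step 8.** The lithiated allenyl ether may attack the acrylate ester or deprotonate the doubly allylic C3a–H, and the acid hydrolysis may give some (E)‑enone. The fallback sets out from 12 and comes back at 18. 2‑Lithio‑1,3‑dithiane (THF, −78 °C) adds 1,2 to give dithianyl carbinol F7. MeI/CaCO3 in aqueous MeCN unmasks α‑hydroxy aldehyde F8. Nozaki–Hiyama–Kishi coupling with (Z)‑1‑bromoprop‑1‑ene (CrCl2, NiCl2 cat., DMF) gives (Z)‑allylic diol F9 with retention of alkene geometry. Dess–Martin periodinane oxidises only the secondary allylic alcohol to give 18.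

- **Step 10.** C8 is flanked by a quaternary centre and the lactone oxygen, so carboxylate attack may be slow, and prolonged heating may erode the (Z)‑enone. The fallback sets out from 20 and comes back at 22. Acid‑catalysed hydrolytic opening with the smaller nucleophile water (HClO4 cat., THF/H2O, 0 °C) gives trans‑diol F10 by attack at C8. 3‑Methylbutanoyl chloride, pyridine and DMAP in CH2Cl2 at 0 °C then acylate only the secondary C8 hydroxyl to give 22.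

Further compounds
F1 | step 4 | tert‑butyldimethyl{[(1R,2S,5R)‑2‑methyl‑5‑(prop‑1‑en‑2‑yl)‑3‑[(triethylsilyl)oxy]cyclohex‑3‑en‑1‑yl]oxy}silane | CC[Si](CC)(CC)OC1=C[C@H](C(C)=C)C[C@@H](O[Si](C)(C)C(C)(C)C)[C@@H]1C
F2 | step 4 | (1S,2R,4R,5S,6R)‑4‑[(tert‑butyldimethylsilyl)oxy]‑5‑methyl‑2‑(prop‑1‑en‑2‑yl)‑6‑[(triethylsilyl)oxy]bicyclo[4.1.0]heptane | CC[Si](CC)(CC)O[C@]12C[C@H]1[C@H](C(C)=C)C[C@@H](O[Si](C)(C)C(C)(C)C)[C@@H]2C
F3 | step 4 | (4S,6R,7S)‑6‑[(tert‑butyldimethylsilyl)oxy]‑3‑chloro‑7‑methyl‑4‑(prop‑1‑en‑2‑yl)cycloheptan‑1‑one (both C3 epimers) | O=C1CC(Cl)[C@H](C(C)=C)C[C@@H](O[Si](C)(C)C(C)(C)C)[C@@H]1C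
F4 | step 4 | (4R,6R,7S)‑6‑[(tert‑butyldimethylsilyl)oxy]‑7‑methyl‑4‑(prop‑1‑en‑2‑yl)cyclohept‑2‑en‑1‑one | O=C1C=C[C@H](C(C)=C)C[C@@H](O[Si](C)(C)C(C)(C)C)[C@@H]1C
F5 | step 4 | 2‑[(1R,5S,6R)‑6‑[(tert‑butyldimethylsilyl)oxy]‑5‑methyl‑4‑oxocyclohept‑2‑en‑1‑yl]prop‑2‑enal | O=C1C=C[C@H](C(=C)C=O)C[C@@H](O[Si](C)(C)C(C)(C)C)[C@@H]1C
F6 | step 4 | 2‑[(1R,5S,6R)‑6‑[(tert‑butyldimethylsilyl)oxy]‑5‑methyl‑4‑oxocyclohept‑2‑en‑1‑yl]prop‑2‑enoic acid | O=C1C=C[C@H](C(=C)C(=O)O)C[C@@H](O[Si](C)(C)C(C)(C)C)[C@@H]1C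
F7 | step 8 | methyl 2‑[(1R,4R,5S,6R)‑6‑[(tert‑butyldimethylsilyl)oxy]‑4‑(1,3‑dithian‑2‑yl)‑4‑hydroxy‑5‑methylcyclohept‑2‑en‑1‑yl]prop‑2‑enoate | S1CCCSC1[C@@]1(O)C=C[C@H](C(=C)C(=O)OC)C[C@@H](O[Si](C)(C)C(C)(C)C)[C@@H]1C
F8 | step 8 | methyl 2‑[(1R,4R,5S,6R)‑6‑[(tert‑butyldimethylsilyl)oxy]‑4‑formyl‑4‑hydroxy‑5‑methylcyclohept‑2‑en‑1‑yl]prop‑2‑enoate | O=C[C@@]1(O)C=C[C@H](C(=C)C(=O)OC)C[C@@H](O[Si](C)(C)C(C)(C)C)[C@@H]1C
F9 | step 8 | methyl 2‑[(1R,4R,5S,6R)‑6‑[(tert‑butyldimethylsilyl)oxy]‑4‑hydroxy‑4‑[(2Z)‑1‑hydroxybut‑2‑en‑1‑yl]‑5‑methylcyclohept‑2‑en‑1‑yl]prop‑2‑enoate (both carbinol epimers) | C/C=C\C(O)[C@@]1(O)C=C[C@H](C(=C)C(=O)OC)C[C@@H](O[Si](C)(C)C(C)(C)C)[C@@H]1C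
F10 | step 10 | (3aS,5R,6S,7S,8S,8aR)‑7‑[(2Z)‑but‑2‑enoyl]‑5‑[(tert‑butyldimethylsilyl)oxy]‑7,8‑dihydroxy‑6‑methyl‑3‑methylideneoctahydro‑2H‑cyclohepta[b]furan‑2‑one | C=C1C(=O)O[C@@H]2[C@H]1C[C@@H](O[Si](C)(C)C(C)(C)C)[C@H](C)[C@@](O)(C(=O)/C=C\C)[C@H]2O
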